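**Strategy.** The cyclohexane ring of the 6-oxabicyclo[3.2.1]octane core (C1–C5, C8) is closed by an anionic (4+2) annulation. It inserts an acetyl unit (C2, C3) between an ester α-carbon (C1, whose ester carbon is C7) and an allylic chloride carbon (C4). Crossed Claisen acylation forms C1–C2, then β-keto ester dianion γ-alkylation forms C3–C4 in the same flask. The step exploits the 1,3-oxygen pattern C7–C1–C2 (a latent β-keto ester) and C4–C5 as a 2-substituted allyl electrophile. The precursor, a tert-butyl 3-[2-(chloromethyl)allyl]pentanoate, comes from periodate ring cleavage of (R)-limonene oxide, whose stereocentre becomes C8 and controls C1, C5 and C2.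

Key step: step 6

Remark on numbering: bicycle atoms are C1 (quaternary bridgehead with methyl and C7H2), C2 (CHOH), C3 and C4 (CH2), C5 (bridgehead with methyl and O6), O6, C7 (CH2O), C8 (CH carrying the side chain).
Remark on the starting material: commercial (+)-limonene oxide is taken as the cis/trans mixture of the (4R) epoxide; both isomers give the same cleavage product.

Step 1
Reactants: 1 (4R)-limonene 1,2-oxide (cis/trans mixture)
Product: 2 (3R)-6-oxo-3-(prop-1-en-2-yl)heptanal
Conditions: H5IO6, THF/H2O, 0 °C → rt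
Reagents that add atoms: water, O
Why: Epoxide hydrolysis to the trans-diol and periodate glycol cleavage open the terpene ring, both epoxide isomers converge on one keto aldehyde, and the untouched stereocentre becomes C8 of the target.

Step 2
Reactants: 2 (3R)-6-oxo-3-(prop-1-en-2-yl)heptanal
Product: 3 (3R)-6-oxo-3-(prop-1-en-2-yl)heptanoic acid
Conditions: NaClO2, NaH2PO4, 2-methylbut-2-ene, t-BuOH/H2O, 0 °C → rt
Reagents that add atoms: sodium chlorite, [Na+].[O-]Cl=O
Why: Pinnick oxidation takes the aldehyde to the acid (future C7) while the scavenger protects the isopropenyl group from hypochlorous acid.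

Step 3
Reactants: 3 (3R)-6-oxo-3-(prop-1-en-2-yl)heptanoic acid
Product: 4 tert-butyl (3R)-6-oxo-3-(prop-1-en-2-yl)heptanoate
Conditions: Boc2O, DMAP (cat.), t-BuOH, 35 °C
Reagents that add atoms: di-tert-butyl dicarbonate, CC(C)(C)OC(=O)OC(=O)OC(C)(C)C; tert-butanol, CC(C)(C)O
Why: DMAP-catalysed mixed-anhydride esterification gives an ester that can be enolised, resists attack at its own carbonyl and can later leave as isobutene.

Step 4
Reactants: 4 tert-butyl (3R)-6-oxo-3-(prop-1-en-2-yl)heptanoate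
Product: 5 tert-butyl (3R)-5-(2-methyl-1,3-dioxolan-2-yl)-3-(prop-1-en-2-yl)pentanoate
Conditions: ethylene glycol, PPTS (cat.), benzene, reflux (Dean–Stark)
Reagents that add atoms: ethylene glycol, OCCO
Why: Ketalisation masks the methyl ketone against the amide bases and hydride used later, and the weak acid leaves the tert-butyl ester and the alkene alone.

Step 5
Reactants: 5 tert-butyl (3R)-5-(2-methyl-1,3-dioxolan-2-yl)-3-(prop-1-en-2-yl)pentanoate
Product: 6 tert-butyl (3R)-3-(3-chloroprop-1-en-2-yl)-5-(2-methyl-1,3-dioxolan-2-yl)pentanoate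
Conditions: Ca(OCl)2, CO2 (dry ice), CH2Cl2/H2O, 0 °C
Reagents that add atoms: calcium hypochlorite, [Ca+2].[O-]Cl.[O-]Cl
Why: Ene-type allylic chlorination by hypochlorous acid puts chlorine on the terminal CH2 and the tertiary cation loses a methyl proton, giving the 2-(chloromethyl)allyl unit without touching the stereocentre.

Step 6
Reactants: 6 tert-butyl (3R)-3-(3-chloroprop-1-en-2-yl)-5-(2-methyl-1,3-dioxolan-2-yl)pentanoate; 7 1-acetylimidazole
Product: 9 tert-butyl (2R)-2-[2-(2-methyl-1,3-dioxolan-2-yl)ethyl]-3-methylidene-6-oxocyclohexane-1-carboxylate (C1 epimers), via acyclic beta-keto ester 8 (not isolated)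
Conditions: LiN(i-Pr)2 (1.05 equiv), THF, −78 °C; 7 (1.0 equiv), −78 → −30 °C; LiN(i-Pr)2 (2.3 equiv), −78 → 0 °C; aq. NH4Cl
Reagents that add atoms: none
Why: The ester enolate is C-acetylated by 7 (crossed Claisen condensation), forming C1–C2 and leaving 8 as its monoanion; a second deprotonation at the acetyl methyl gives the β-keto ester dianion, whose γ-carbon displaces the allylic chloride and forms C3–C4. The closest known reaction types are the Claisen acylation of ester enolates and the γ-alkylation of acetoacetate dianions, run here in one flask as an anionic (4+2) annulation. The cyclohexanone closes in the 6-(enolendo)-exo-tet mode, and SN2 or SN2' attack on the symmetrical 2-substituted allyl unit gives the same methylidene ring. C8 is untouched, and the new α-centre (C1) is an epimerisable β-keto ester carbon, so it needs no control here and is fixed in step 7. The step needs γ- over α- or O-alkylation and six- over four-membered closure: the dianion reacts at its more basic γ-carbon, the α-carbon could only close a cyclobutane, and the tert-butyl group blocks attack at the ester carbonyl.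

Step 7
Reactants: 9 tert-butyl (2R)-2-[2-(2-methyl-1,3-dioxolan-2-yl)ethyl]-3-methylidene-6-oxocyclohexane-1-carboxylate (C1 epimers)
Product: 10 tert-butyl (1S,2S)-1-methyl-2-[2-(2-methyl-1,3-dioxolan-2-yl)ethyl]-3-methylidene-6-oxocyclohexane-1-carboxylate
Conditions: K2CO3, MeI, acetone, rt → 40 °C
Reagents that add atoms: iodomethane, CI
Why: C-alkylation of the β-keto ester enolate: the neighbouring side chain, flanked by two sp2 carbons, should sit pseudoaxial to avoid allylic strain, so iodomethane enters from the opposite face and the methyl ends trans to the chain (ester cis), which sets quaternary C1.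

Step 8
Reactants: 10 tert-butyl (1S,2S)-1-methyl-2-[2-(2-methyl-1,3-dioxolan-2-yl)ethyl]-3-methylidene-6-oxocyclohexane-1-carboxylate
Product: 11 (1S,5S,8R)-1,5-dimethyl-8-[2-(2-methyl-1,3-dioxolan-2-yl)ethyl]-6-oxabicyclo[3.2.1]octane-2,7-dione
Conditions: [N,N'-bis(3,5-di-tert-butylsalicylidene)cyclohexane-1,2-diaminato]cobalt C36H52CoN2O2 (divalent cobalt, 5 mol%), N-fluoro-2,4,6-trimethylpyridinium triflate, (Me2SiH)2O, PhCF3, rt
Reagents that add atoms: none
Why: Cobalt–salen hydrogen-atom-transfer hydroacyloxylation of an alkenyl ester: a cobalt hydride adds H to the exocyclic CH2, radical–polar crossover gives a cation equivalent at C5 that the axial ester carbonyl captures with loss of isobutene, and since the lactone can only bridge cis-1,3-diaxially C5 is set, while the acid-free conditions spare the ketal and avoid cationic scrambling at C8.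

Step 9
Reactants: 11 (1S,5S,8R)-1,5-dimethyl-8-[2-(2-methyl-1,3-dioxolan-2-yl)ethyl]-6-oxabicyclo[3.2.1]octane-2,7-dione
Product: 12 (1S,2R,3R,4R)-3-(hydroxymethyl)-1,3-dimethyl-2-[2-(2-methyl-1,3-dioxolan-2-yl)ethyl]cyclohexane-1,4-diol
Conditions: LiAlH4, THF, −78 °C → rt
Reagents that add atoms: none
Why: Hydride reduction: the ketone should react first, on the rigid bicycle, from the face opposite the lactone bridge (axial attack), giving the equatorial C2 alcohol, and on warming the lactone is opened to the diol.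

Step 10
Reactants: 12 (1S,2R,3R,4R)-3-(hydroxymethyl)-1,3-dimethyl-2-[2-(2-methyl-1,3-dioxolan-2-yl)ethyl]cyclohexane-1,4-diol
Product: 15 4-[(1R,2R,5S,8R)-2-hydroxy-1,5-dimethyl-6-oxabicyclo[3.2.1]octan-8-yl]butan-2-one, via primary tosylate 13 (not isolated), via dioxolane-protected bicyclic ether 14 (not isolated)
Conditions: TsCl (1.2 equiv), pyridine, DMAP (cat.), 0 → 60 °C; then 2 M HCl, THF, rt
Reagents that add atoms: water, O
Why: Selective tosylation of the primary alcohol and intramolecular Williamson etherification by the 1,3-diaxial tertiary hydroxyl (5-exo-tet, no cation at C5) rebuild the O6–C7 bridge at the ether level, and the aqueous acid then hydrolyses the dioxolane.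

Step 11
Reactants: 15 4-[(1R,2R,5S,8R)-2-hydroxy-1,5-dimethyl-6-oxabicyclo[3.2.1]octan-8-yl]butan-2-one; 16 ethyl 2-[di(propan-2-yloxy)phosphoryl]acetate
Product: 17 ethyl (2E)-5-[(1R,2R,5S,8R)-2-hydroxy-1,5-dimethyl-6-oxabicyclo[3.2.1]octan-8-yl]-3-methylpent-2-enoate
Conditions: NaH (2.5 equiv), THF, 0 °C → rt
Reagents that add atoms: none
Why: Horner–Wadsworth–Emmons olefination of the methyl ketone, in which the bulky diisopropyl phosphonate should favour the E enoate and any Z isomer would be removed by chromatography.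

Step 12
Reactants: 17 ethyl (2E)-5-[(1R,2R,5S,8R)-2-hydroxy-1,5-dimethyl-6-oxabicyclo[3.2.1]octan-8-yl]-3-methylpent-2-enoate
Product: 18 (2E)-5-[(1R,2R,5S,8R)-2-hydroxy-1,5-dimethyl-6-oxabicyclo[3.2.1]octan-8-yl]-3-methylpent-2-en-1-ol
Conditions: i-Bu2AlH (4 equiv), CH2Cl2, −78 → 0 °C
Reagents that add atoms: none
Why: 1,2-Reduction of the enoate gives the allylic alcohol without changing the alkene geometry.

Step 13
Reactants: 18 (2E)-5-[(1R,2R,5S,8R)-2-hydroxy-1,5-dimethyl-6-oxabicyclo[3.2.1]octan-8-yl]-3-methylpent-2-en-1-ol; 19 7-hydroxy-2H-chromen-2-one (umbelliferone)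
Product: 20 7-{[(2E)-5-[(1R,2R,5S,8R)-2-hydroxy-1,5-dimethyl-6-oxabicyclo[3.2.1]octan-8-yl]-3-methylpent-2-en-1-yl]oxy}-2H-chromen-2-one (CNP0178104.1)
Conditions: PPh3, DIAD, THF, 0 °C → rt
Reagents that add atoms: none
Why: Mitsunobu etherification, in which the acidic phenol displaces the activated primary allylic alcohol by SN2 while the hindered secondary alcohol next to quaternary C1 should not react.

**Compound list**

1 | (4R)-limonene 1,2-oxide [(4R)-1-methyl-4-(prop-1-en-2-yl)-7-oxabicyclo[4.1.0]heptane; cis/trans mixture] | CC12OC1C[C@@H](CC2)C(C)=C | starting material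
2 | (3R)-6-oxo-3-(prop-1-en-2-yl)heptanal | O=CC[C@@H](CCC(C)=O)C(C)=C | intermediate
3 | (3R)-6-oxo-3-(prop-1-en-2-yl)heptanoic acid | OC(=O)C[C@@H](CCC(C)=O)C(C)=C | intermediate
4 | tert-butyl (3R)-6-oxo-3-(prop-1-en-2-yl)heptanoate | CC(C)(C)OC(=O)C[C@@H](CCC(C)=O)C(C)=C | intermediate
5 | tert-butyl (3R)-5-(2-methyl-1,3-dioxolan-2-yl)-3-(prop-1-en-2-yl)pentanoate | CC(C)(C)OC(=O)C[C@@H](CCC1(C)OCCO1)C(C)=C | intermediate
6 | tert-butyl (3R)-3-(3-chloroprop-1-en-2-yl)-5-(2-methyl-1,3-dioxolan-2-yl)pentanoate | CC(C)(C)OC(=O)C[C@@H](CCC1(C)OCCO1)C(=C)CCl | intermediate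
7 | 1-acetylimidazole | CC(=O)n1ccnc1 | starting material
8 | tert-butyl (3R)-2-acetyl-3-(3-chloroprop-1-en-2-yl)-5-(2-methyl-1,3-dioxolan-2-yl)pentanoate (C2 epimers) | CC(=O)C(C(=O)OC(C)(C)C)[C@@H](CCC1(C)OCCO1)C(=C)CCl | intermediate (not isolated)
9 | tert-butyl (2R)-2-[2-(2-methyl-1,3-dioxolan-2-yl)ethyl]-3-methylidene-6-oxocyclohexane-1-carboxylate (C1 epimers) | CC1(OCCO1)CC[C@@H]1C(C(=O)OC(C)(C)C)C(=O)CCC1=C | intermediate
10 | tert-butyl (1S,2S)-1-methyl-2-[2-(2-methyl-1,3-dioxolan-2-yl)ethyl]-3-methylidene-6-oxocyclohexane-1-carboxylate (methyl trans to the side chain) | CC1(OCCO1)CC[C@@H]1[C@](C)(C(=O)OC(C)(C)C)C(=O)CCC1=C | intermediate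
11 | (1S,5S,8R)-1,5-dimethyl-8-[2-(2-methyl-1,3-dioxolan-2-yl)ethyl]-6-oxabicyclo[3.2.1]octane-2,7-dione | CC1(OCCO1)CC[C@@H]1[C@]2(C)C(=O)O[C@@]1(C)CCC2=O | intermediate
12 | (1S,2R,3R,4R)-3-(hydroxymethyl)-1,3-dimethyl-2-[2-(2-methyl-1,3-dioxolan-2-yl)ethyl]cyclohexane-1,4-diol | CC1(OCCO1)CC[C@@H]1[C@](C)(CO)[C@H](O)CC[C@]1(C)O | intermediate
13 | primary 4-methylbenzenesulfonate of triol 12 (stereocentres as in 12) | CC1(OCCO1)CC[C@@H]1[C@](C)(COS(=O)(=O)c2ccc(C)cc2)[C@H](O)CC[C@]1(C)O | intermediate (not isolated)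
14 | (1R,2R,5S,8R)-1,5-dimethyl-8-[2-(2-methyl-1,3-dioxolan-2-yl)ethyl]-6-oxabicyclo[3.2.1]octan-2-ol | CC1(OCCO1)CC[C@@H]1[C@]2(C)CO[C@@]1(C)CC[C@H]2O | intermediate (not isolated)
15 | 4-[(1R,2R,5S,8R)-2-hydroxy-1,5-dimethyl-6-oxabicyclo[3.2.1]octan-8-yl]butan-2-one | CC(=O)CC[C@@H]1[C@]2(C)CO[C@@]1(C)CC[C@H]2O | intermediate
16 | ethyl 2-[di(propan-2-yloxy)phosphoryl]acetate | CCOC(=O)CP(=O)(OC(C)C)OC(C)C | starting material
17 | ethyl (2E)-5-[(1R,2R,5S,8R)-2-hydroxy-1,5-dimethyl-6-oxabicyclo[3.2.1]octan-8-yl]-3-methylpent-2-enoate | C/C(=C\C(=O)OCC)CC[C@@H]1[C@]2(C)CO[C@@]1(C)CC[C@H]2O | intermediate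
18 | (2E)-5-[(1R,2R,5S,8R)-2-hydroxy-1,5-dimethyl-6-oxabicyclo[3.2.1]octan-8-yl]-3-methylpent-2-en-1-ol | C/C(=C\CO)CC[C@@H]1[C@]2(C)CO[C@@]1(C)CC[C@H]2O | intermediate
19 | 7-hydroxy-2H-chromen-2-one (umbelliferone) | Oc1ccc2ccc(=O)oc2c1 | starting material
20 | 7-{[(2E)-5-[(1R,2R,5S,8R)-2-hydroxy-1,5-dimethyl-6-oxabicyclo[3.2.1]octan-8-yl]-3-methylpent-2-en-1-yl]oxy}-2H-chromen-2-one | C/C(=C\COc1ccc2ccc(=O)oc2c1)CC[C@@H]1[C@]2(C)CO[C@@]1(C)CC[C@H]2O | target

**Step count.** Total: 13 steps. Longest linear sequence: 13 steps, from 1 to 20.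

**Steps most likely to fail**

Step 6. The first enolate may close a four-membered ring before it is acylated, or the dianion may be lost to intramolecular O-alkylation, so that the two bonds do not form in sequence. The fallback sets out from 6 and returns at 9, reversing the order of the two bond formations. The lithium enolate of ethyl acetate (LiN(SiMe3)2, THF/DMPU, −78 °C, NaI cat.) is alkylated by chloride 6 to give the mixed diester 1-tert-butyl 7-ethyl (3R)-3-[2-(2-methyl-1,3-dioxolan-2-yl)ethyl]-4-methylideneheptanedioate F1. Dieckmann condensation (KOt-Bu, THF, 0 °C) then closes the ring; only the enolate next to the tert-butyl ester can attack the unhindered ethyl ester, so the same β-keto ester 9 should result.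

Step 8. Hydrogen-atom transfer may end in alkene isomerisation or simple reduction instead of capture by the ester oxygen. The fallback sets out from 10 and returns at 11. Iodolactonisation (I2, NaHCO3, MeCN, 0 °C) lets the tert-butyl ester carbonyl open the iodonium ion at the tertiary carbon with loss of isobutene, giving the iodomethyl lactone (1S,5S,8R)-5-(iodomethyl)-1-methyl-8-[2-(2-methyl-1,3-dioxolan-2-yl)ethyl]-6-oxabicyclo[3.2.1]octane-2,7-dione F2 with the same forced cis-bridging. Radical deiodination (n-Bu3SnH, AIBN, benzene, 80 °C) then gives 11.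

Step 11. Olefination of an unhindered methyl ketone may proceed with poor E/Z control. The fallback sets out from 15 and returns at 18, bypassing steps 11 and 12.
- Silylation (t-BuMe2SiOTf, 2,6-lutidine, CH2Cl2, −78 °C) gives 4-[(1R,2R,5S,8R)-2-{[tert-butyl(dimethyl)silyl]oxy}-1,5-dimethyl-6-oxabicyclo[3.2.1]octan-8-yl]butan-2-one F3.
- The methyl ketone is converted through its kinetic enol phosphate (LiN(i-Pr)2, ClP(O)(OEt)2, THF, −78 °C; then LiN(i-Pr)2, −78 °C → rt) into the terminal alkyne tert-butyl{[(1R,2R,5S,8R)-8-(but-3-yn-1-yl)-1,5-dimethyl-6-oxabicyclo[3.2.1]octan-2-yl]oxy}dimethylsilane F4.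
- Negishi carboalumination (Me3Al, (C5H5)2ZrCl2, CH2Cl2, 0 °C → rt; then paraformaldehyde) adds methyl and the metal syn across the alkyne, so only the E alcohol (2E)-5-[(1R,2R,5S,8R)-2-{[tert-butyl(dimethyl)silyl]oxy}-1,5-dimethyl-6-oxabicyclo[3.2.1]octan-8-yl]-3-methylpent-2-en-1-ol F5 should form.
- Bu4NF in THF removes the silyl group to give 18.

Further compounds
F1 | step 6 | 1-tert-butyl 7-ethyl (3R)-3-[2-(2-methyl-1,3-dioxolan-2-yl)ethyl]-4-methylideneheptanedioate | CC(C)(C)OC(=O)C[C@@H](CCC1(C)OCCO1)C(=C)CCC(=O)OCC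
F2 | step 8 | (1S,5S,8R)-5-(iodomethyl)-1-methyl-8-[2-(2-methyl-1,3-dioxolan-2-yl)ethyl]-6-oxabicyclo[3.2.1]octane-2,7-dione | CC1(OCCO1)CC[C@@H]1[C@]2(C)C(=O)O[C@@]1(CI)CCC2=O
F3 | step 11 | 4-[(1R,2R,5S,8R)-2-{[tert-butyl(dimethyl)silyl]oxy}-1,5-dimethyl-6-oxabicyclo[3.2.1]octan-8-yl]butan-2-one | CC(=O)CC[C@@H]1[C@]2(C)CO[C@@]1(C)CC[C@H]2O[Si](C)(C)C(C)(C)C
F4 | step 11 | tert-butyl{[(1R,2R,5S,8R)-8-(but-3-yn-1-yl)-1,5-dimethyl-6-oxabicyclo[3.2.1]octan-2-yl]oxy}dimethylsilane | C#CCC[C@@H]1[C@]2(C)CO[C@@]1(C)CC[C@H]2O[Si](C)(C)C(C)(C)C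
F5 | step 11 | (2E)-5-[(1R,2R,5S,8R)-2-{[tert-butyl(dimethyl)silyl]oxy}-1,5-dimethyl-6-oxabicyclo[3.2.1]octan-8-yl]-3-methylpent-2-en-1-ol | C/C(=C\CO)CC[C@@H]1[C@]2(C)CO[C@@]1(C)CC[C@H]2O[Si](C)(C)C(C)(C)C
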